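The readings are simulated with constants of no real substance, noise included.

If two starting material make one target in a single step, each flask can be reckoned by its dose, k[starting material]t with the charged concentration and with k the constant by which starting material itself falls (the dimensionless time of second-order kinetics), and the target share is dose over one plus dose.

| flask | starting material | temperature | remark | time |
|---|---|---|---|---|
| beta | 0.050 M | 35 °C | run made earlier |  |
| theta | 0.20 M | 65 °C | run made earlier |  |
| Wednesday's | 0.10 M | 65 °C |  | 12 h |
| Friday's | 0.10 M | 40 °C |  | 12 h |
| Tuesday's | 0.10 M |  | at 90 °C until 2.5 h, from then on at 40 °C | 12 h |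
| Saturday's | 0.10 M | 90 °C |  | 12 h |

- beta (time / h: target / %): 4.00: 0.3; 8.00: 0; 20.0: 0.3; 40.0: 0.5
- theta (time / h: target / %): 0.833: 0.3; 2.00: 2.5; 4.00: 3.7; 10.0: 9.0

(standard deviation of a reading: 0.5 percentage points)

- percentages count the starting material that a species holds: one target counts as two

* the flask that comes out highest in amount of target, in percent of the starting material charged, or "all alike" when all lie within 1.5 percentage points (Wednesday's / Friday's / Tuesday's / Saturday's / all alike)
* target at the end, in percent of the starting material charged, Wednesday's
* target at the end, in percent of the starting material charged, Friday's
* target at the end, in percent of the starting material charged, Tuesday's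
* target at the end, in percent of the starting material charged, Saturday's

In logarithms, concentration, time and temperature each add their decades to the dose. The theta run's last reading gives a dose of 0.0989 and the beta run's 0.00503. Per unit of charge and time, theta therefore runs 1.29 decades faster, a weak figure, since that beta reading of 0.5% carries a scatter of 0.5 percentage points. Wednesday's shares theta's temperature, so I reckon a dose of 0.0593, which is 5.60% target. Taking the decades as proportional to degrees, Friday's dose is 0.00495, which is 0.493%. My dose for Saturday's flask, k[starting material]t at its temperature, is 0.711, which is 41.5%. Doses add along a run, so Tuesday's gets 0.152, which is 13.2%. I commit to Saturday's, whose dose is larger than the others.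

The forecast uses the same form with an activation energy of 85 kJ/mol. It names Saturday's, with 5.5%, 0.5%, 8.8% and 30% in the order asked, so it stands lower than I do on Saturday's and on Tuesday's. It adds: “Saturday's should be highest, unless the target is lost or reverses at 90 °C, which is untested.”

The flasks give Saturday's as highest, with 5.73%, 0.366%, 12.5% and 23.9%.

    2 starting material → target (k = 0.00565 L mol⁻¹ min⁻¹, Ea = 102 kJ mol⁻¹)
    starting material + target → side product (k = 0.0215 L mol⁻¹ min⁻¹, Ea = 87.0 kJ mol⁻¹)
    (constants at 90 °C)

In Saturday's flask, target is made 2.43 times faster than it is used up at 3.98 h, but 1.08 times at 12.0 h. By then that flask holds 26.8% as side product beside 23.9% target, and my dose of 0.711 had given more target than that, 41.5%.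

For the flask like Saturday's but charged at 0.025 M, the dose is a quarter of that, 0.178, which gives 15.1% target. That flask computes to 14.0%, with 4.05% side product.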